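The quinone ring is cut across C2=C3 and across the C1–C8a aryl–acyl bond, leaving a two-carbon piece (C1–C2 with the butanoyloxy side chain) and a four-atom piece (C3–C4(=O)–C4a–C8a). Both bonds form in one Rh(III)-catalysed C–H annulation between an α-aroyl sulfoxonium ylide and a terminal alkyne: the ylide carbon becomes C3, the alkyne CH becomes C1. The step exploits C8a–H, the only C–H ortho to the C4 carbonyl on the 5,8-dioxygenated ring (C5 is blocked by oxygen). Precursors are the bis-MOM gentisoyl sulfoxonium ylide and the (R)-propargylic butanoate; oxidation at C1 and MOM removal complete the naphthazarin.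

Key step: step 8

Remark: "butylshikonin" is taken as the butanoate ester of shikonin, (R) at the side-chain carbinol carbon as the SMILES shows; the naphthazarin tautomers interconvert, so the 2-substituted 5,8-dihydroxy-1,4-naphthoquinone form drawn is the compound obtained.

**Step 1**
Reactants: 1 4-methylpent-3-enoic acid
Product: 3 N-methoxy-N,4-dimethylpent-3-enamide, via acyl imidazolide 2 (not isolated)
Conditions: CDI, CH2Cl2, 0 °C to rt; then MeNH(OMe)·HCl, rt
Reagents that add atoms: 1,1'-carbonyldiimidazole, O=C(n1ccnc1)n1ccnc1 (imidazolyl group of 2 only); N,O-dimethylhydroxylamine hydrochloride, CNOC.Cl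
Why: Weinreb amide formation by CDI activation and aminolysis of the acyl imidazolide under near-neutral conditions should leave the β,γ-alkene in place.

**Step 2**
Reactants: 3 N-methoxy-N,4-dimethylpent-3-enamide
Product: 4 6-methyl-1-(trimethylsilyl)hept-5-en-1-yn-3-one
Conditions: TMS-acetylene, n-BuLi, THF, −78 °C; then 3, −78 to 0 °C; 1 M HCl quench at 0 °C
Reagents that add atoms: ethynyltrimethylsilane, C#C[Si](C)(C)C
Why: Weinreb ketone synthesis, in which the lithium acetylide adds once to give a chelated tetrahedral intermediate that collapses to the ynone only on quench.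

**Step 3**
Reactants: 4 6-methyl-1-(trimethylsilyl)hept-5-en-1-yn-3-one
Product: 5 (3R)-6-methyl-1-(trimethylsilyl)hept-5-en-1-yn-3-ol
Conditions: Ru[(R,R)-TsDPEN](p-cymene) (0.5 mol %), i-PrOH, rt, no added base
Reagents that add atoms: none
Why: Noyori asymmetric transfer hydrogenation of an alkynyl ketone, in which the alkynyl group takes the place of an aryl group in the catalyst pocket, so the (R,R)-catalyst is expected to set the (R)-carbinol (the enantiomeric catalyst would be used if the sense proved opposite), and the base-free medium should avoid conjugation of the β,γ-alkene.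

**Step 4**
Reactants: 5 (3R)-6-methyl-1-(trimethylsilyl)hept-5-en-1-yn-3-ol
Product: 6 (3R)-6-methylhept-5-en-1-yn-3-ol
Conditions: K2CO3 (0.2 equiv), MeOH, 0 °C to rt
Reagents that add atoms: none
Why: Base-catalysed methanolysis of the alkynyl C–Si bond (protodesilylation) does not touch the stereocentre.

**Step 5**
Reactants: 6 (3R)-6-methylhept-5-en-1-yn-3-ol
Product: 7 (3R)-6-methylhept-5-en-1-yn-3-yl butanoate
Conditions: butanoic anhydride, Et3N, DMAP (cat.), CH2Cl2, 0 °C to rt
Reagents that add atoms: butanoic anhydride, CCCC(=O)OC(=O)CCC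
Why: DMAP-catalysed acylation of the secondary alcohol proceeds at oxygen with retention at the carbinol carbon.

**Step 6**
Reactants: 8 methyl 2,5-dihydroxybenzoate
Product: 9 methyl 2,5-bis(methoxymethoxy)benzoate
Conditions: NaH, MOMCl, DMF, 0 °C to rt
Reagents that add atoms: chloromethyl methyl ether, COCCl
Why: Williamson-type O-alkylation of both phenoxides gives MOM ethers that should survive the ylide, rhodium and oxidation steps and leave under mild acid.

**Step 7**
Reactants: 9 methyl 2,5-bis(methoxymethoxy)benzoate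
Product: 10 1-[2,5-bis(methoxymethoxy)phenyl]-2-[dimethyl(oxo)-λ6-sulfanylidene]ethan-1-one
Conditions: Me3S(O)I, KOtBu, THF, reflux; then 9, reflux
Reagents that add atoms: trimethylsulfoxonium iodide, C[S+](C)(C)=O.[I-]
Why: Acyl substitution of the methyl ester by dimethylsulfoxonium methylide (Corey–Chaykovsky reagent) gives the stabilised β-keto sulfoxonium ylide.

**Step 8**
Reactants: 7 (3R)-6-methylhept-5-en-1-yn-3-yl butanoate; 10 1-[2,5-bis(methoxymethoxy)phenyl]-2-[dimethyl(oxo)-λ6-sulfanylidene]ethan-1-one
Product: 11 (1R)-1-[4-hydroxy-5,8-bis(methoxymethoxy)naphthalen-2-yl]-4-methylpent-3-en-1-yl butanoate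
Conditions: [Cp*Rh(MeCN)3](SbF6)2 (5 mol %), PivOH (0.5 equiv), DCE, 80 °C, 7 added slowly to 10 (1.5 equiv)
Reagents that add atoms: none
Why: The ylide carbonyl oxygen directs carboxylate-assisted rhodation of the only free ortho C–H (C6 of the aryl ring, C2 being blocked by OMOM); the terminal alkyne then inserts into the Rh–aryl bond with the aryl group delivered to the unsubstituted alkyne carbon, the tethered ylide carbon binds rhodium and loses DMSO to give a Rh carbene, and migratory insertion of the alkenyl group onto that carbene followed by protonation of the resulting rhodium naphtholate releases the 1-naphthol and Rh(III). The closest known reaction type is the Cp*Rh(III)-catalysed redox-neutral [4+2] annulation of α-aroyl sulfoxonium ylides with alkynes to 1-naphthols. The six-membered carbocycle is closed as a formal [4+2] annulation (four atoms CH–C(=O)–C(ipso)–C(ortho) from 10, two from the alkyne), the ring-closing event being the alkenyl-to-carbene migratory insertion within a seven-membered rhodacycle. No new stereocentre is formed, and the propargylic C–O stereocentre is a spectator that should be carried through unchanged. The step needs alkyne regioselectivity, which the steric bias of a terminal alkyne (branched carbon next to Rh, CH terminus next to the arene) and coordination of the butanoate carbonyl should secure, and it needs carbene formation to outrun β-acyloxy elimination from the alkenyl–rhodium intermediate, which the chelated, intramolecular ylide should favour.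

**Step 9**
Reactants: 11 (1R)-1-[4-hydroxy-5,8-bis(methoxymethoxy)naphthalen-2-yl]-4-methylpent-3-en-1-yl butanoate
Product: 12 (1R)-1-[5,8-bis(methoxymethoxy)-1,4-dioxo-1,4-dihydronaphthalen-2-yl]-4-methylpent-3-en-1-yl butanoate
Conditions: (KSO3)2NO (2.5 equiv), KH2PO4 buffer, acetone–H2O, 0 °C to rt
Reagents that add atoms: potassium nitrosodisulfonate (Fremy's salt), [K+].[K+].[O]N(S(=O)(=O)[O-])S(=O)(=O)[O-]
Why: Teuber oxidation, in which the naphthoxyl radical couples with a second nitroxyl at the free para carbon and loses imidodisulfonate, should give the 1,4-quinone without touching the alkene, ester or acetals.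

**Step 10**
Reactants: 12 (1R)-1-[5,8-bis(methoxymethoxy)-1,4-dioxo-1,4-dihydronaphthalen-2-yl]-4-methylpent-3-en-1-yl butanoate
Product: 13 butyrylshikonin, (1R)-1-(5,8-dihydroxy-1,4-dioxo-1,4-dihydronaphthalen-2-yl)-4-methylpent-3-en-1-yl butanoate
Conditions: TFA–CH2Cl2 (1:10), 0 °C, short reaction time; aq. NaHCO3 work-up; protect from light
Reagents that add atoms: none
Why: Acid-catalysed acetal cleavage of the two peri-MOM ethers is driven by the hydrogen-bonded naphthazarin leaving group and should be fast enough at 0 °C to spare the alkene and the butanoate at the electron-poor, non-ionising carbinol carbon.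

**Compound list**
1 | 4-methylpent-3-enoic acid | CC(C)=CCC(=O)O | starting material
2 | 1-(4-methylpent-3-enoyl)-1H-imidazole (acyl imidazolide, not isolated) | CC(C)=CCC(=O)n1ccnc1 | intermediate
3 | N-methoxy-N,4-dimethylpent-3-enamide | CC(C)=CCC(=O)N(C)OC | intermediate
4 | 6-methyl-1-(trimethylsilyl)hept-5-en-1-yn-3-one | CC(C)=CCC(=O)C#C[Si](C)(C)C | intermediate
5 | (3R)-6-methyl-1-(trimethylsilyl)hept-5-en-1-yn-3-ol | O[C@H](CC=C(C)C)C#C[Si](C)(C)C | intermediate
6 | (3R)-6-methylhept-5-en-1-yn-3-ol | O[C@H](CC=C(C)C)C#C | intermediate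
7 | (3R)-6-methylhept-5-en-1-yn-3-yl butanoate | CCCC(=O)O[C@H](CC=C(C)C)C#C | intermediate
8 | methyl 2,5-dihydroxybenzoate (methyl gentisate) | COC(=O)c1cc(O)ccc1O | starting material
9 | methyl 2,5-bis(methoxymethoxy)benzoate | COC(=O)c1cc(OCOC)ccc1OCOC | intermediate
10 | 1-[2,5-bis(methoxymethoxy)phenyl]-2-[dimethyl(oxo)-λ6-sulfanylidene]ethan-1-one | CS(C)(=O)=CC(=O)c1cc(OCOC)ccc1OCOC | intermediate
11 | (1R)-1-[4-hydroxy-5,8-bis(methoxymethoxy)naphthalen-2-yl]-4-methylpent-3-en-1-yl butanoate | CCCC(=O)O[C@H](CC=C(C)C)c1cc(O)c2c(OCOC)ccc(OCOC)c2c1 | intermediate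
12 | (1R)-1-[5,8-bis(methoxymethoxy)-1,4-dioxo-1,4-dihydronaphthalen-2-yl]-4-methylpent-3-en-1-yl butanoate | CCCC(=O)O[C@H](CC=C(C)C)C1=CC(=O)c2c(OCOC)ccc(OCOC)c2C1=O | intermediate
13 | butyrylshikonin, (1R)-1-(5,8-dihydroxy-1,4-dioxo-1,4-dihydronaphthalen-2-yl)-4-methylpent-3-en-1-yl butanoate | CCCC(=O)O[C@H](CC=C(C)C)C1=CC(=O)c2c(O)ccc(O)c2C1=O | target

**Step count and risks**
Total step count: 10. Longest linear sequence: 8 steps (steps 1–5, then 8, 9 and 10).

Steps most likely to fail:

Step 8 (key step). What may go wrong: β-acyloxy elimination from the alkenyl–rhodium intermediate (allene formation and loss of the stereocentre), oligomerisation of the terminal alkyne at rhodium, or slow metalation of a C–H flanked by an alkoxy group. The fallback sets out from 7 and comes back at 12; it builds the ring by a Dötz benzannulation, which brings the C1 oxygen in with the ring. Commercial hydroquinone would be bis-protected (NaH, MOMCl, DMF) to 1,4-bis(methoxymethoxy)benzene F1. Ortho-lithiation of F1 (n-BuLi, TMEDA, THF, 0 °C), addition to Cr(CO)6 and O-methylation (MeOTf) should give the Fischer carbene complex pentacarbonyl{[2,5-bis(methoxymethoxy)phenyl](methoxy)methylidene}chromium F2. Heating F2 with 7 (t-BuOMe, 55 °C) should give (1R)-1-[1-hydroxy-4-methoxy-5,8-bis(methoxymethoxy)naphthalen-2-yl]-4-methylpent-3-en-1-yl butanoate F3, with the alkyne substituent next to the new phenol as usual for terminal alkynes. Oxidative demethylation of F3 with CAN (MeCN–H2O, 0 °C) should deliver 12, so step 9 is not needed on this path.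

Step 9. What may go wrong: coupling of the bulky nitroxyl radical at the ortho carbon instead of the hindered para carbon (ortho-quinone formation), or stalled conversion. The fallback sets out from 11 and comes back at 12; it replaces the radical oxidation by a two-electron oxidative dearomatisation with a small nucleophile. PhI(OAc)2 (2.2 equiv) in MeOH at 0 °C should give the para-quinone monoketal (1R)-1-[1,1-dimethoxy-5,8-bis(methoxymethoxy)-4-oxo-1,4-dihydronaphthalen-2-yl]-4-methylpent-3-en-1-yl butanoate F4, and mild ketal hydrolysis (aq. AcOH–THF, rt) should release 12.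

Step 10. What may go wrong: acid-promoted addition to the trisubstituted alkene, or ester participation and loss at the side chain, before both acetals are cleaved. The fallback sets out from 8 and comes back at 13; it replaces the acid-labile MOM ethers by PMB ethers that are removed oxidatively at neutral pH. Alkylation of 8 (PMBCl, K2CO3, DMF) would give methyl 2,5-bis[(4-methoxyphenyl)methoxy]benzoate F5. Ylide formation as in step 7 would give 1-{2,5-bis[(4-methoxyphenyl)methoxy]phenyl}-2-[dimethyl(oxo)-λ6-sulfanylidene]ethan-1-one F6. Annulation of F6 with 7 as in step 8 would give (1R)-1-{4-hydroxy-5,8-bis[(4-methoxyphenyl)methoxy]naphthalen-2-yl}-4-methylpent-3-en-1-yl butanoate F7. Teuber oxidation as in step 9 would give (1R)-1-{5,8-bis[(4-methoxyphenyl)methoxy]-1,4-dioxo-1,4-dihydronaphthalen-2-yl}-4-methylpent-3-en-1-yl butanoate F8. DDQ (CH2Cl2–pH 7 buffer, 0 °C to rt) should then cleave both PMB ethers of F8 to give 13.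

Further compounds
F1 | step 8 | 1,4-bis(methoxymethoxy)benzene | COCOc1ccc(OCOC)cc1
F2 | step 8 | pentacarbonyl{[2,5-bis(methoxymethoxy)phenyl](methoxy)methylidene}chromium | COC(c1cc(OCOC)ccc1OCOC)=[Cr](=C=O)(=C=O)(=C=O)(=C=O)=C=O
F3 | step 8 | (1R)-1-[1-hydroxy-4-methoxy-5,8-bis(methoxymethoxy)naphthalen-2-yl]-4-methylpent-3-en-1-yl butanoate | CCCC(=O)O[C@H](CC=C(C)C)c1cc(OC)c2c(OCOC)ccc(OCOC)c2c1O
F4 | step 9 | (1R)-1-[1,1-dimethoxy-5,8-bis(methoxymethoxy)-4-oxo-1,4-dihydronaphthalen-2-yl]-4-methylpent-3-en-1-yl butanoate | CCCC(=O)O[C@H](CC=C(C)C)C1=CC(=O)c2c(OCOC)ccc(OCOC)c2C1(OC)OC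
F5 | step 10 | methyl 2,5-bis[(4-methoxyphenyl)methoxy]benzoate | COC(=O)c1cc(OCc2ccc(OC)cc2)ccc1OCc1ccc(OC)cc1
F6 | step 10 | 1-{2,5-bis[(4-methoxyphenyl)methoxy]phenyl}-2-[dimethyl(oxo)-λ6-sulfanylidene]ethan-1-one | CS(C)(=O)=CC(=O)c1cc(OCc2ccc(OC)cc2)ccc1OCc1ccc(OC)cc1
F7 | step 10 | (1R)-1-{4-hydroxy-5,8-bis[(4-methoxyphenyl)methoxy]naphthalen-2-yl}-4-methylpent-3-en-1-yl butanoate | CCCC(=O)O[C@H](CC=C(C)C)c1cc(O)c2c(OCc3ccc(OC)cc3)ccc(OCc3ccc(OC)cc3)c2c1
F8 | step 10 | (1R)-1-{5,8-bis[(4-methoxyphenyl)methoxy]-1,4-dioxo-1,4-dihydronaphthalen-2-yl}-4-methylpent-3-en-1-yl butanoate | CCCC(=O)O[C@H](CC=C(C)C)C1=CC(=O)c2c(OCc3ccc(OC)cc3)ccc(OCc3ccc(OC)cc3)c2C1=O
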